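**Retrosynthetic overview**
1. 16-epi-Luffarin L (16) ⇐ O-desilylation of 15.
2. Key disconnection at the lactone C16–O bond: 15 ⇐ alkenyl iodide 10 + dienoic acid 14. The alkenylpalladium species adds to the terminal alkene (C14–C15), and the C18 carboxylate then closes enantioselectively onto C16 of the π-allyl (new step, sets 16R).
3. 10 ⇐ bromide 4 + propargyl alcohol 5 (anti-carbomagnesiation/iodination fixes the 13Z alkene); 4 ⇐ (+)-sclareolide 1 (C5 and C10 from the chiral pool).
4. 14 ⇐ propargyl alcohol 5 (carboxylation, anti-hydroiodination, vinyl Suzuki coupling).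
5. Ring order: rings A and B (trans-decalin) come intact from 1; the butenolide ring is closed in step 9.

Notation: Dr = (4aS,8aS)-2,5,5,8a-tetramethyl-3,4,4a,5,6,7,8,8a-octahydronaphthalen-1-yl, the trans-fused drim-8-en-9-yl unit (C5–H α, C10–CH3 β, tetrasubstituted C8=C9). Side-chain atoms carry luffarin numbering (C11–C19, C24, C25).

Assumption: the facial sense of the new palladium step cannot be known before it is run; the phosphoramidite is used as whichever antipode gives 16R, to be assigned from the first run.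

**Step 1**
Reactants: 1 (+)-sclareolide
Product: 2 methyl 2-Dr-acetate
Conditions: conc. H2SO4 (1.5 equiv), MeOH, 65 °C
Reagents that add atoms: methanol, CO
Why: Acid-promoted alkyl–oxygen cleavage of the tertiary lactone (E1 dehydration) coupled to Fischer esterification drains the C8 cation to the most substituted, thermodynamically favoured C8=C9 alkene, while C5 and C10 are not touched.

**Step 2**
Reactants: 2 methyl 2-Dr-acetate
Product: 3 2-Dr-ethanol
Conditions: LiAlH4, THF, 0 °C → rt
Reagents that add atoms: none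
Why: LiAlH4 ester reduction, to which the isolated tetrasubstituted alkene is inert.

**Step 3**
Reactants: 3 2-Dr-ethanol
Product: 4 2-Dr-ethyl bromide
Conditions: CBr4, PPh3, CH2Cl2, 0 °C → rt
Reagents that add atoms: carbon tetrabromide, BrC(Br)(Br)Br
Why: Appel bromination, an SN2 displacement at the primary carbinol under neutral conditions that leave the acid-sensitive tetrasubstituted alkene alone.

**Step 4**
Reactants: 4 2-Dr-ethyl bromide; 5 prop-2-yn-1-ol
Product: 9 (2Z)-3-iodo-2-(2-Dr-ethyl)prop-2-en-1-ol, via Grignard reagent 6 (not isolated), via chloromagnesium prop-2-yn-1-olate 7 (not isolated), via alkenylmagnesium chelate 8 (not isolated)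
Conditions: Mg, Et2O, 35 °C; 5 (1.2 equiv)/i-PrMgCl (1.2 equiv), Et2O, −20 °C; CuI (10 mol%), −20 °C → rt; then I2, −40 → 0 °C
Reagents that add atoms: iodine, II
Why: Duboudin-type CuI-catalysed anti-carbomagnesiation of the propargylic magnesium alkoxide puts the alkyl group on the internal alkyne carbon and magnesium on the terminal carbon cis to CH2O (five-membered chelate), so iodinolysis with retention gives only the Z iodide that later becomes the C13=C14 alkene with CH2OH cis to C15.

**Step 5**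
Reactants: 9 (2Z)-3-iodo-2-(2-Dr-ethyl)prop-2-en-1-ol
Product: 10 tert-butyldimethylsilyl ether of 9
Conditions: TBSCl, imidazole, DMF, rt
Reagents that add atoms: tert-butyldimethylsilyl chloride, CC(C)(C)[Si](C)(C)Cl
Why: Standard silyl ether formation blocks the C25 hydroxyl, which sits cis to the new allyl unit in step 9 and would otherwise close a dihydropyran on it.

**Step 6**
Reactants: 5 prop-2-yn-1-ol
Product: 12 4-hydroxybut-2-ynoic acid, via bis(bromomagnesium) propynolate 11 (not isolated)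
Conditions: EtMgBr (2.1 equiv), THF, 0 → 40 °C; CO2, 0 °C; aq. HCl
Reagents that add atoms: carbon dioxide, O=C=O
Why: Carboxylation of the acetylenic Grignard reagent (Iotsitch reagent) of the alkoxide with CO2 delivers C19 on the alkyne terminus.

**Step 7**
Reactants: 12 4-hydroxybut-2-ynoic acid
Product: 13 (2Z)-4-hydroxy-3-iodobut-2-enoic acid
Conditions: LiI (1.3 equiv), AcOH (1.5 equiv), MeCN, 70 °C
Reagents that add atoms: lithium iodide, [Li+].[I-]
Why: Stereospecific anti hydroiodination of the ynoic acid (conjugate addition of iodide, then anti protonation) gives the Z β-iodo acid, whose CH2OH is trans to CO2H and so cannot lactonise.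

**Step 8**
Reactants: 13 (2Z)-4-hydroxy-3-iodobut-2-enoic acid
Product: 14 (2E)-3-(hydroxymethyl)penta-2,4-dienoic acid
Conditions: vinylboronic acid pinacol ester (1.3 equiv), PdCl2(dppf) (3 mol%), K2CO3 (3 equiv), THF/H2O 4:1, 50 °C; then pH 3, 0 °C (kept cold, used promptly)
Reagents that add atoms: vinylboronic acid pinacol ester, C=CB1OC(C)(C)C(C)(C)O1
Why: Suzuki–Miyaura coupling with retention of alkene geometry puts the vinyl group cis to CO2H, the arrangement needed for ring closure in step 9.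

**Step 9**
Reactants: 10 tert-butyldimethylsilyl ether of 9; 14 (2E)-3-(hydroxymethyl)penta-2,4-dienoic acid (1.5 equiv)
Product: 15 (5R)-5-[(2Z)-3-{[(tert-butyldimethylsilyl)oxy]methyl}-5-Dr-pent-2-en-1-yl]-4-(hydroxymethyl)furan-2(5H)-one
Conditions: Pd2(dba)3 (2.5 mol%), phosphoramidite [BINOL-derived N,N-bis(1-phenylethyl)phosphoramidite, 11 mol%; all-like diastereomer, as the enantiomer that delivers 15], K2CO3 (2.5 equiv), 1,4-dioxane, 50 °C
Reagents that add atoms: none
Why: Proposed new method: an asymmetric Heck insertion/π-allyl lactonisation cascade in which the alkenylpalladium iodide formed from 10 and zerovalent palladium adds across the terminal C15=C16 bond of the dienoate (alkenyl to C15, as in the known coupling of vinylic halides with 1,3-dienes and nucleophiles), and the resulting η3-allylpalladium (C16–C17–C18) is trapped at C16 by its own C18 carboxylate anti to palladium, which closes the butenolide, leaves C17=C18 in the ring, keeps the 13Z geometry and returns zerovalent palladium, so that C16 is set as R in the C–O bond-forming step under control of the phosphoramidite (the diastereomeric allyl complexes can interconvert by π–σ–π through the C18-bound σ-form, and the remote C5/C10 centres exert no influence); the closest known reaction types are the Larock heteroannulation of 1,3-dienes, the palladium-catalysed coupling–cyclisation of 2,3-allenoic acids with organic halides to butenolides (the same carboxylate closure onto an allyl terminus) and phosphoramidite-controlled asymmetric Heck/Tsuji–Trost difunctionalisation of dienes, none of which has been shown enantioselectively for a 3-substituted 2,4-dienoic acid with an alkenyl iodide.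

**Step 10**
Reactants: 15 (5R)-5-[(2Z)-3-{[(tert-butyldimethylsilyl)oxy]methyl}-5-Dr-pent-2-en-1-yl]-4-(hydroxymethyl)furan-2(5H)-one
Product: 16 16-epi-luffarin L
Conditions: HF·pyridine, pyridine, THF, 0 °C → rt
Reagents that add atoms: none
Why: Fluoride-mediated desilylation under buffered, non-basic conditions frees the C25 hydroxyl without epimerising the base-sensitive C16–H of the butenolide.

**Compound list**
1 | (+)-sclareolide, (3aR,5aS,9aS,9bR)-3a,6,6,9a-tetramethyldecahydronaphtho[2,1-b]furan-2(1H)-one | CC1(C)CCC[C@@]2(C)[C@H]1CC[C@@]1(C)OC(=O)C[C@@H]12 | starting material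
2 | methyl 2-Dr-acetate, methyl 2-[(4aS,8aS)-2,5,5,8a-tetramethyl-3,4,4a,5,6,7,8,8a-octahydronaphthalen-1-yl]acetate | CC1=C(CC(=O)OC)[C@@]2(C)CCCC(C)(C)[C@@H]2CC1 | intermediate
3 | 2-Dr-ethanol | CC1=C(CCO)[C@@]2(C)CCCC(C)(C)[C@@H]2CC1 | intermediate
4 | 2-Dr-ethyl bromide | CC1=C(CCBr)[C@@]2(C)CCCC(C)(C)[C@@H]2CC1 | intermediate
5 | prop-2-yn-1-ol (propargyl alcohol) | C#CCO | starting material
6 | Grignard reagent, 2-Dr-ethylmagnesium bromide | CC1=C(CC[Mg]Br)[C@@]2(C)CCCC(C)(C)[C@@H]2CC1 | intermediate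
7 | chloromagnesium prop-2-yn-1-olate | C#CCO[Mg]Cl | intermediate
8 | alkenylmagnesium chelate, (Z)-BrMg–CH=C(CH2CH2Dr)–CH2O–MgCl with Mg cis to CH2O | CC1=C(CC/C(=C/[Mg]Br)CO[Mg]Cl)[C@@]2(C)CCCC(C)(C)[C@@H]2CC1 | intermediate
9 | (2Z)-3-iodo-2-(2-Dr-ethyl)prop-2-en-1-ol (I cis to CH2OH) | CC1=C(CC/C(=C/I)CO)[C@@]2(C)CCCC(C)(C)[C@@H]2CC1 | intermediate
10 | tert-butyldimethylsilyl ether of 9, tert-butyl{[(2Z)-3-iodo-2-(2-Dr-ethyl)prop-2-en-1-yl]oxy}dimethylsilane | CC1=C(CC/C(=C/I)CO[Si](C)(C)C(C)(C)C)[C@@]2(C)CCCC(C)(C)[C@@H]2CC1 | intermediate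
11 | bis(bromomagnesium) propynolate, BrMg–C≡C–CH2–O–MgBr | Br[Mg]C#CCO[Mg]Br | intermediate
12 | 4-hydroxybut-2-ynoic acid | OCC#CC(=O)O | intermediate
13 | (2Z)-4-hydroxy-3-iodobut-2-enoic acid (I cis to CO2H) | OC/C(I)=C/C(=O)O | intermediate
14 | (2E)-3-(hydroxymethyl)penta-2,4-dienoic acid (vinyl cis to CO2H) | OC/C(C=C)=C/C(=O)O | intermediate
15 | (5R)-5-[(2Z)-3-{[(tert-butyldimethylsilyl)oxy]methyl}-5-Dr-pent-2-en-1-yl]-4-(hydroxymethyl)furan-2(5H)-one | CC1=C(CC/C(=C/C[C@H]2OC(=O)C=C2CO)CO[Si](C)(C)C(C)(C)C)[C@@]2(C)CCCC(C)(C)[C@@H]2CC1 | intermediate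
16 | 16-epi-luffarin L, (5R)-4-(hydroxymethyl)-5-[(2Z)-3-(hydroxymethyl)-5-Dr-pent-2-en-1-yl]furan-2(5H)-one | CC1=C(CC/C(=C/C[C@H]2OC(=O)C=C2CO)CO)[C@@]2(C)CCCC(C)(C)[C@@H]2CC1 | target

**Totals**
Total step count: 10. Longest linear sequence: 7 steps (1, 2, 3, 4, 5, 9, 10); steps 6–8 make the second fragment.

**Steps most likely to fail, with fallbacks**

Step 9 (the new cascade). Risks are β-hydride elimination of the allyl intermediate to the conjugated trienoic acid and incomplete ligand control at C16; the 16R/16S products differ only at a remote centre and will not separate easily. Fallback with known chemistry, setting out from 10 (and 13) and coming back at 16: iodine–lithium exchange on 10 (t-BuLi, Et2O, −78 °C) and opening of ethylene oxide (BF3·OEt2) give the homoallylic alcohol (3Z)-4-{[(tert-butyldimethylsilyl)oxy]methyl}-6-Dr-hex-3-en-1-ol F1. Dess–Martin periodinane (NaHCO3, CH2Cl2, 0 °C) oxidises it to the β,γ-unsaturated aldehyde (3Z)-4-{[(tert-butyldimethylsilyl)oxy]methyl}-6-Dr-hex-3-enal F2, used at once. In parallel 13 is esterified (MeOH, cat. H2SO4) to methyl (2Z)-4-hydroxy-3-iodobut-2-enoate F3 and silylated (TBSCl, imidazole) to methyl (2Z)-4-[(tert-butyldimethylsilyl)oxy]-3-iodobut-2-enoate F4. An asymmetric Nozaki–Hiyama–Kishi coupling of F2 with F4 (CrCl2, NiCl2 cat., chiral sulfonamide ligand, THF) sets C16 by C–C bond formation, and the chromium alkoxide lactonises onto the cis ester to give the bis-silyl ether (5R)-5-[(2Z)-3-{[(tert-butyldimethylsilyl)oxy]methyl}-5-Dr-pent-2-en-1-yl]-4-{[(tert-butyldimethylsilyl)oxy]methyl}furan-2(5H)-one F5. HF·pyridine then gives 16.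

Step 4 (carbomagnesiation with the valuable Grignard reagent 6 as limiting component; competing protonation of 6 and 8 by the acetylenic C–H). Fallback setting out from 4 and coming back at 10: Grignard reagent 6 (from 4 and Mg) is acylated with N-methoxy-N-methyl-2-[(tert-butyldimethylsilyl)oxy]acetamide (THF, 0 °C) to the α-silyloxy ketone 1-[(tert-butyldimethylsilyl)oxy]-4-Dr-butan-2-one F6. A Stork–Zhao–Wittig iodomethylenation (Ph3P+CH2I I−, NaN(SiMe3)2, THF, −78 °C), expected to be Z-selective as for other α-alkoxy ketones, gives 10 directly.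

Step 1 (mixture of alkene regioisomers instead of clean C8=C9). Fallback setting out from 1 and coming back at 2: saponification and O-methylation (KOH, MeOH; then MeI, DMF) give the hydroxy ester methyl 2-[(1R,2R,4aS,8aS)-2-hydroxy-2,5,5,8a-tetramethyldecahydronaphthalen-1-yl]acetate F7. Dehydration with SOCl2/pyridine (CH2Cl2, −78 °C) gives the exocyclic Δ8(17) ester (methyl 2-[(4aS,8aS)-5,5,8a-trimethyl-2-methylidenedecahydronaphthalen-1-yl]acetate, C9–H α) F8 together with the Δ7 ester (methyl 2-[(4aS,8aS)-2,5,5,8a-tetramethyl-1,4,4a,5,6,7,8,8a-octahydronaphthalen-1-yl]acetate, C9–H α) F9. I2 (cat.) in toluene at 80 °C isomerises both to the tetrasubstituted alkene 2.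

**Further compounds**
F1 | step 9 | (3Z)-4-{[(tert-butyldimethylsilyl)oxy]methyl}-6-Dr-hex-3-en-1-ol | CC1=C(CC/C(=C/CCO)CO[Si](C)(C)C(C)(C)C)[C@@]2(C)CCCC(C)(C)[C@@H]2CC1
F2 | step 9 | (3Z)-4-{[(tert-butyldimethylsilyl)oxy]methyl}-6-Dr-hex-3-enal | CC1=C(CC/C(=C/CC=O)CO[Si](C)(C)C(C)(C)C)[C@@]2(C)CCCC(C)(C)[C@@H]2CC1
F3 | step 9 | methyl (2Z)-4-hydroxy-3-iodobut-2-enoate | OC/C(I)=C/C(=O)OC
F4 | step 9 | methyl (2Z)-4-[(tert-butyldimethylsilyl)oxy]-3-iodobut-2-enoate | CC(C)(C)[Si](C)(C)OC/C(I)=C/C(=O)OC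
F5 | step 9 | (5R)-5-[(2Z)-3-{[(tert-butyldimethylsilyl)oxy]methyl}-5-Dr-pent-2-en-1-yl]-4-{[(tert-butyldimethylsilyl)oxy]methyl}furan-2(5H)-one | CC1=C(CC/C(=C/C[C@H]2OC(=O)C=C2CO[Si](C)(C)C(C)(C)C)CO[Si](C)(C)C(C)(C)C)[C@@]2(C)CCCC(C)(C)[C@@H]2CC1
F6 | step 4 | 1-[(tert-butyldimethylsilyl)oxy]-4-Dr-butan-2-one | CC1=C(CCC(=O)CO[Si](C)(C)C(C)(C)C)[C@@]2(C)CCCC(C)(C)[C@@H]2CC1
F7 | step 1 | methyl 2-[(1R,2R,4aS,8aS)-2-hydroxy-2,5,5,8a-tetramethyldecahydronaphthalen-1-yl]acetate | CC1(C)CCC[C@@]2(C)[C@H]1CC[C@@](C)(O)[C@@H]2CC(=O)OC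
F8 | step 1 | exocyclic Δ8(17) isomer of 2, methyl 2-[(4aS,8aS)-5,5,8a-trimethyl-2-methylidenedecahydronaphthalen-1-yl]acetate (C9–H α) | CC1(C)CCC[C@@]2(C)[C@H]1CCC(=C)[C@@H]2CC(=O)OC
F9 | step 1 | Δ7 isomer of 2, methyl 2-[(4aS,8aS)-2,5,5,8a-tetramethyl-1,4,4a,5,6,7,8,8a-octahydronaphthalen-1-yl]acetate (C9–H α) | CC1(C)CCC[C@@]2(C)[C@H]1CC=C(C)[C@@H]2CC(=O)OC
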